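## Retrosynthetic overview

1. Target 28 ⇐ Schenck ene reaction of the (2Z)-6-methylhepta-2,5-dien-2-yl precursor 27. The enone comes from Saegusa–Ito oxidation of a silyl enol ether that masks the ketone, the Z-trisubstituted alkene from syn-carbocupration of an ynoate, and the prenyl terminus from a copper-catalysed allylic coupling.
2. cis-4-Methyl-5-alkylcyclopent-2-enone ⇐ syn-hydrogenation of a 2-alkyl-3-methylcyclopent-2-enone, closed by aldol condensation of a 1,4-diketone that is carried as a 5-methylfuran.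
3. Cyclopentane ⇐ Wolff ring contraction of a 2-diazocyclohexanone. The enabling feature is the ring carbon that bears OH and CH2OAc: this carbon and its exocyclic CH2OAc carbon are read as the α-carbon and the carbonyl carbon of a cyclohexanone, and the dienyl-bearing ring CH then lies para to that carbonyl.
4. Cyclohexanone ⇐ enantioselective Diels–Alder reaction of 2-silyloxy-3-furfurylbutadiene 3 with acrylate 4. It makes the two ring bonds CH2–C(OH) and CH2–CH(dienyl) that survive into the cyclopentane.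
5. Ring order: six-membered carbocycle (step 3), contracted to the cyclopentane (step 7), cyclopentenone ring last (step 9, enone in step 19).

Key step: step 3

Assumption: the (S)-configured oxazaborolidinium catalyst is taken to give the (1R)-adduct 5; if the facial sense proves opposite, the (R)-catalyst is used.

## Route

Step 1
Reactants: 1 4-(5-methylfuran-2-yl)butan-2-one
Product: 2 3-[(5-methylfuran-2-yl)methyl]but-3-en-2-one
Conditions: (CH2O)n, i-Pr2NH·CF3CO2H, CF3CO2H (cat.), THF, reflux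
Reagents that add atoms: formaldehyde (from paraformaldehyde), C=O
Why: Mannich-type α-methylenation should occur through the more substituted enol, at the CH2 next to the furfuryl group, and loss of the amine gives the 1,1-disubstituted enone.

Step 2
Reactants: 2 3-[(5-methylfuran-2-yl)methyl]but-3-en-2-one
Product: 3 triisopropyl({3-[(5-methylfuran-2-yl)methyl]buta-1,3-dien-2-yl}oxy)silane
Conditions: i-Pr3SiOTf, Et3N, CH2Cl2, 0 °C
Reagents that add atoms: triisopropylsilyl trifluoromethanesulfonate, CC(C)[Si](C(C)C)(C(C)C)OS(=O)(=O)C(F)(F)F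
Why: Soft enolisation of the cross-conjugated enone can only take place at the methyl group, which gives the 2-silyloxydiene.

Step 3
Reactants: 3 triisopropyl({3-[(5-methylfuran-2-yl)methyl]buta-1,3-dien-2-yl}oxy)silane; 4 2,2,2-trifluoroethyl prop-2-enoate
Product: 5 2,2,2-trifluoroethyl (1R)-3-[(5-methylfuran-2-yl)methyl]-4-(triisopropylsilyloxy)cyclohex-3-ene-1-carboxylate
Conditions: (S)-3,3-diphenyl-1-(o-tolyl)tetrahydropyrrolo[1,2-c][1,3,2]oxazaborole (20 mol%), Tf2NH (18 mol%), CH2Cl2, −78 → −40 °C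
Reagents that add atoms: none
Why: The protonated oxazaborolidine binds the acrylate carbonyl and the silyloxydiene adds in a concerted, asynchronous Diels–Alder reaction; the closest precedent is the enantioselective cycloaddition of 2-(triisopropylsilyloxy)butadiene with trifluoroethyl acrylate under this catalyst type. The six-membered carbocycle closes in a suprafacial [4+2] mode and is the ring later contracted to the cyclopentane, so the two bonds made here (diene CH2 next to the silyloxy carbon to the acrylate CH2, and the other diene CH2 to the acrylate CH) are two ring bonds of the target. The only new stereocenter, the ester-bearing carbon, is set by the catalyst, which shields one face of the bound acrylate. The step needs para regioselectivity, which the 2-silyloxy group secures because the adjacent diene terminus carries the largest HOMO coefficient and bonds to the acrylate β-carbon. The 2,3-disubstitution holds the diene s-cis, and the 2,5-dialkylfuran should be a far poorer diene and nucleophile at low temperature.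

Step 4
Reactants: 5 2,2,2-trifluoroethyl (1R)-3-[(5-methylfuran-2-yl)methyl]-4-(triisopropylsilyloxy)cyclohex-3-ene-1-carboxylate
Product: 6 (1R)-N-methoxy-N-methyl-3-[(5-methylfuran-2-yl)methyl]-4-(triisopropylsilyloxy)cyclohex-3-ene-1-carboxamide
Conditions: MeNH(OMe)·HCl, i-PrMgCl, THF, −20 °C
Reagents that add atoms: N,O-dimethylhydroxylamine hydrochloride, CNOC.Cl
Why: Aminolysis of the activated ester by the chloromagnesium amide gives the N-methoxy-N-methyl amide, whose α-hydrogen is not acidic enough to put the only stereocenter at risk and which later stops hydride reduction at the aldehyde.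

Step 5
Reactants: 6 (1R)-N-methoxy-N-methyl-3-[(5-methylfuran-2-yl)methyl]-4-(triisopropylsilyloxy)cyclohex-3-ene-1-carboxamide
Product: 7 (1R,3S)-N-methoxy-N-methyl-3-[(5-methylfuran-2-yl)methyl]-4-oxocyclohexane-1-carboxamide
Conditions: 1 M HCl, THF, 0 °C; then DBU (cat.), CH2Cl2, rt
Reagents that add atoms: none
Why: Hydrolysis of the silyl enol ether followed by equilibration at the ketone α-carbon should place the furfuryl group equatorial and cis to the equatorial amide (1,3-diequatorial), while the amide-bearing center is not enolised.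

Step 6
Reactants: 7 (1R,3S)-N-methoxy-N-methyl-3-[(5-methylfuran-2-yl)methyl]-4-oxocyclohexane-1-carboxamide
Product: 9 (1S,3S)-5-diazo-N-methoxy-N-methyl-3-[(5-methylfuran-2-yl)methyl]-4-oxocyclohexane-1-carboxamide, via trifluoroacetyl ketone 8 (not isolated)
Conditions: LiN(SiMe3)2, THF, −78 °C; CF3CO2CH2CF3; then MsN3, Et3N, MeCN, rt
Reagents that add atoms: methanesulfonyl azide, CS(=O)(=O)N=[N+]=[N-]
Why: Kinetic enolisation at the unhindered α-CH2, C-trifluoroacetylation and deacylative (Regitz-type) diazo transfer should place the diazo group on the ring CH2 that was the silyloxy-side diene terminus.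

Step 7
Reactants: 9 (1S,3S)-5-diazo-N-methoxy-N-methyl-3-[(5-methylfuran-2-yl)methyl]-4-oxocyclohexane-1-carboxamide
Product: 12 methyl (1R,2S,4S)-1-hydroxy-4-[methoxy(methyl)carbamoyl]-2-[(5-methylfuran-2-yl)methyl]cyclopentane-1-carboxylate, via ketene 10 (not isolated), via lithium enolate 11 (not isolated)
Conditions: hν (>300 nm), THF, −78 °C; LiOMe, −78 °C; 2-(benzenesulfonyl)-3-phenyloxaziridine, −78 °C; aq. NH4Cl
Reagents that add atoms: lithium methoxide, [Li+].[O-]C; 2-(benzenesulfonyl)-3-phenyloxaziridine, O=S(=O)(N1OC1c1ccccc1)c1ccccc1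
Why: Photochemical Wolff rearrangement contracts the ring with retention at the migrating furfuryl-bearing carbon, methoxide adds to the dialkylketene to give the ester enolate regiospecifically, and oxygen transfer to the enolate face anti to the two cis ring substituents should set the tertiary carbinol center.

Step 8
Reactants: 12 methyl (1R,2S,4S)-1-hydroxy-4-[methoxy(methyl)carbamoyl]-2-[(5-methylfuran-2-yl)methyl]cyclopentane-1-carboxylate
Product: 13 methyl (1R,2S,4S)-2-(2,5-dioxohexyl)-1-hydroxy-4-[methoxy(methyl)carbamoyl]cyclopentane-1-carboxylate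
Conditions: 2 M aq. HCl, THF, 60 °C
Reagents that add atoms: water, O
Why: Acid hydrolysis of the 2,5-dialkylfuran (reverse Paal–Knorr reaction) unmasks the 1,4-diketone, and the hindered ester and the amide should survive.

Step 9
Reactants: 13 methyl (1R,2S,4S)-2-(2,5-dioxohexyl)-1-hydroxy-4-[methoxy(methyl)carbamoyl]cyclopentane-1-carboxylate
Product: 14 methyl (1R,2S,4S)-1-hydroxy-4-[methoxy(methyl)carbamoyl]-2-(2-methyl-5-oxocyclopent-1-en-1-yl)cyclopentane-1-carboxylate
Conditions: NaOMe (cat.), MeOH, 50 °C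
Reagents that add atoms: none
Why: Intramolecular aldol condensation of the 2,5-diketone should give the more substituted 2-alkyl-3-methylcyclopent-2-enone, and methoxide in methanol neither cleaves the methyl ester nor epimerises the amide-bearing carbon.

Step 10
Reactants: 14 methyl (1R,2S,4S)-1-hydroxy-4-[methoxy(methyl)carbamoyl]-2-(2-methyl-5-oxocyclopent-1-en-1-yl)cyclopentane-1-carboxylate
Product: 15 methyl (1R,2S,4S)-1-hydroxy-4-[methoxy(methyl)carbamoyl]-2-[(1S,2R)-2-methyl-5-oxocyclopentyl]cyclopentane-1-carboxylate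
Conditions: H2 (4 atm), Pd/C (10%), EtOAc, rt
Reagents that add atoms: none
Why: Heterogeneous syn-hydrogenation sets the two new centers cis, and allylic 1,3-strain holds the C–H of the attached cyclopentane carbon in the enone plane toward the methyl group, so the quaternary carbinol carbon covers one face and hydrogen should enter from the face of the ring CH2.

Step 11
Reactants: 15 methyl (1R,2S,4S)-1-hydroxy-4-[methoxy(methyl)carbamoyl]-2-[(1S,2R)-2-methyl-5-oxocyclopentyl]cyclopentane-1-carboxylate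
Product: 16 methyl (1R,2S,4S)-2-[(1S,5R)-2-(tert-butyldimethylsilyloxy)-5-methylcyclopent-2-en-1-yl]-1-hydroxy-4-[methoxy(methyl)carbamoyl]cyclopentane-1-carboxylate
Conditions: LiN(i-Pr)2 (2.1 equiv), THF, −78 °C; t-BuMe2SiCl, DMPU, −78 → 0 °C
Reagents that add atoms: tert-butyldimethylsilyl chloride, CC(C)(C)[Si](C)(C)Cl
Why: Kinetic deprotonation at the unhindered α′-CH2 and O-silylation give the silyl enol ether, which masks the ketone, protects the cis α-center from epimerisation and fixes the regiochemistry of the later dehydrogenation.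

Step 12
Reactants: 16 methyl (1R,2S,4S)-2-[(1S,5R)-2-(tert-butyldimethylsilyloxy)-5-methylcyclopent-2-en-1-yl]-1-hydroxy-4-[methoxy(methyl)carbamoyl]cyclopentane-1-carboxylate
Product: 18 (1R,2S,4S)-2-[(1S,5R)-2-(tert-butyldimethylsilyloxy)-5-methylcyclopent-2-en-1-yl]-4-ethynyl-1-(hydroxymethyl)cyclopentan-1-ol, via aldehyde 17 (not isolated)
Conditions: i-Bu2AlH (5 equiv), CH2Cl2, −78 → −20 °C; then MeOH, K2CO3, dimethyl (1-diazo-2-oxopropyl)phosphonate, 0 °C → rt
Reagents that add atoms: dimethyl (1-diazo-2-oxopropyl)phosphonate, COP(=O)(OC)C(=[N+]=[N-])C(C)=O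
Why: The hydride reduces the ester to the primary alcohol but stops at the chelated adduct of the N-methoxy-N-methyl amide, which releases the aldehyde on methanolysis for Ohira–Bestmann homologation to the terminal alkyne.

Step 13
Reactants: 18 (1R,2S,4S)-2-[(1S,5R)-2-(tert-butyldimethylsilyloxy)-5-methylcyclopent-2-en-1-yl]-4-ethynyl-1-(hydroxymethyl)cyclopentan-1-ol
Product: 20 methyl 3-[(5R,6S,8S)-6-[(1S,5R)-2-(tert-butyldimethylsilyloxy)-5-methylcyclopent-2-en-1-yl]-2-oxo-1,3-dioxaspiro[4.4]nonan-8-yl]prop-2-ynoate, via open methyl carbonate 19 (not isolated)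
Conditions: n-BuLi (3.1 equiv), THF, −78 °C; ClCO2Me (3.2 equiv), −78 → 0 °C
Reagents that add atoms: methyl chloroformate, COC(=O)Cl
Why: The lithium acetylide is C-acylated to the ynoate, and the primary alkoxide is acylated as well, after which the neighbouring tertiary alkoxide closes the five-membered carbonate that protects the diol.

Step 14
Reactants: 20 methyl 3-[(5R,6S,8S)-6-[(1S,5R)-2-(tert-butyldimethylsilyloxy)-5-methylcyclopent-2-en-1-yl]-2-oxo-1,3-dioxaspiro[4.4]nonan-8-yl]prop-2-ynoate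
Product: 21 methyl (2Z)-3-[(5R,6S,8S)-6-[(1S,5R)-2-(tert-butyldimethylsilyloxy)-5-methylcyclopent-2-en-1-yl]-2-oxo-1,3-dioxaspiro[4.4]nonan-8-yl]but-2-enoate
Conditions: Me2CuLi (from MeLi and CuI), THF, −78 °C; MeOH, −78 °C; aq. NH4Cl
Reagents that add atoms: lithium dimethylcuprate, [Li+].C[Cu-]C
Why: Syn-carbocupration of the ynoate and protonation of the alkenylcuprate with retention at low temperature place methyl and hydrogen cis, so the ring and the ester end up cis, which is the (Z)-trisubstituted alkene.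

Step 15
Reactants: 21 methyl (2Z)-3-[(5R,6S,8S)-6-[(1S,5R)-2-(tert-butyldimethylsilyloxy)-5-methylcyclopent-2-en-1-yl]-2-oxo-1,3-dioxaspiro[4.4]nonan-8-yl]but-2-enoate
Product: 22 (1R,2S,4S)-2-[(1S,5R)-2-(tert-butyldimethylsilyloxy)-5-methylcyclopent-2-en-1-yl]-4-[(2Z)-4-hydroxybut-2-en-2-yl]-1-(hydroxymethyl)cyclopentan-1-ol
Conditions: i-Bu2AlH (6 equiv), CH2Cl2, −78 → 0 °C; aq. KNaC4H4O6
Reagents that add atoms: none
Why: 1,2-Reduction of the enoate gives the (Z)-allylic alcohol without touching the alkene, and the same hydride cleaves the cyclic carbonate back to the diol.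

Step 16
Reactants: 22 (1R,2S,4S)-2-[(1S,5R)-2-(tert-butyldimethylsilyloxy)-5-methylcyclopent-2-en-1-yl]-4-[(2Z)-4-hydroxybut-2-en-2-yl]-1-(hydroxymethyl)cyclopentan-1-ol
Product: 23 (1R,2S,4S)-2-[(1S,5R)-2-(tert-butyldimethylsilyloxy)-5-methylcyclopent-2-en-1-yl]-4-[(2Z)-4-chlorobut-2-en-2-yl]-1-(hydroxymethyl)cyclopentan-1-ol
Conditions: MsCl (1.05 equiv), 2,4,6-collidine, LiCl, DMF, −10 °C
Reagents that add atoms: lithium chloride, [Li+].[Cl-]
Why: The unhindered allylic hydroxyl should be mesylated much faster than the neopentylic and tertiary ones, and direct displacement by chloride gives the primary allylic chloride without transposition or loss of the Z geometry.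

Step 17
Reactants: 23 (1R,2S,4S)-2-[(1S,5R)-2-(tert-butyldimethylsilyloxy)-5-methylcyclopent-2-en-1-yl]-4-[(2Z)-4-chlorobut-2-en-2-yl]-1-(hydroxymethyl)cyclopentan-1-ol; 24 (2-methylprop-1-en-1-yl)magnesium bromide
Product: 25 (1R,2S,4S)-2-[(1S,5R)-2-(tert-butyldimethylsilyloxy)-5-methylcyclopent-2-en-1-yl]-1-(hydroxymethyl)-4-[(2Z)-6-methylhepta-2,5-dien-2-yl]cyclopentan-1-ol
Conditions: Li2CuCl4 (5 mol%), THF, −30 → 0 °C (24 in excess)
Reagents that add atoms: none
Why: Copper-catalysed cross-coupling of the primary allylic chloride with the alkenyl Grignard reagent should occur at the α-carbon with retention of the Z geometry, the excess reagent only deprotonating the diol.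

Step 18
Reactants: 25 (1R,2S,4S)-2-[(1S,5R)-2-(tert-butyldimethylsilyloxy)-5-methylcyclopent-2-en-1-yl]-1-(hydroxymethyl)-4-[(2Z)-6-methylhepta-2,5-dien-2-yl]cyclopentan-1-ol
Product: 26 [(1R,2S,4S)-2-[(1S,5R)-2-(tert-butyldimethylsilyloxy)-5-methylcyclopent-2-en-1-yl]-1-hydroxy-4-[(2Z)-6-methylhepta-2,5-dien-2-yl]cyclopentyl]methyl acetate
Conditions: Ac2O, pyridine, CH2Cl2, 0 °C
Reagents that add atoms: acetic anhydride, CC(=O)OC(C)=O
Why: The primary hydroxyl is acylated selectively because the tertiary hydroxyl is unreactive under these conditions.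

Step 19
Reactants: 26 [(1R,2S,4S)-2-[(1S,5R)-2-(tert-butyldimethylsilyloxy)-5-methylcyclopent-2-en-1-yl]-1-hydroxy-4-[(2Z)-6-methylhepta-2,5-dien-2-yl]cyclopentyl]methyl acetate
Product: 27 [(1R,2S,4S)-1-hydroxy-4-[(2Z)-6-methylhepta-2,5-dien-2-yl]-2-[(1S,2R)-2-methyl-5-oxocyclopent-3-en-1-yl]cyclopentyl]methyl acetate
Conditions: Pd(OAc)2 (1.1 equiv), MeCN, rt
Reagents that add atoms: none
Why: Saegusa–Ito oxidation (palladium enolate, then β-hydride elimination) gives the enone at the position fixed by the silyl enol ether under base-free conditions, so the cis α-center should be kept.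

Step 20
Reactants: 27 [(1R,2S,4S)-1-hydroxy-4-[(2Z)-6-methylhepta-2,5-dien-2-yl]-2-[(1S,2R)-2-methyl-5-oxocyclopent-3-en-1-yl]cyclopentyl]methyl acetate
Product: 28 [(1R,2S,4S)-4-[(2Z,4E)-6-hydroperoxy-6-methylhepta-2,4-dien-2-yl]-1-hydroxy-2-[(1S,2R)-2-methyl-5-oxocyclopent-3-en-1-yl]cyclopentyl]methyl acetate
Conditions: O2, hν (visible), tetraphenylporphyrin (cat.), CH2Cl2, 0 °C
Reagents that add atoms: dioxygen, O=O
Why: In the Schenck ene reaction singlet oxygen should bond to the tertiary carbon of the terminal trisubstituted alkene and abstract the doubly allylic hydrogen, which moves the double bond into conjugation as the (E)-alkene and leaves the tertiary hydroperoxide.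

## Compound list

1 | 4-(5-methylfuran-2-yl)butan-2-one | CC(=O)CCc1ccc(C)o1 | starting material
2 | 3-[(5-methylfuran-2-yl)methyl]but-3-en-2-one | CC(=O)C(=C)Cc1ccc(C)o1 | intermediate
3 | triisopropyl({3-[(5-methylfuran-2-yl)methyl]buta-1,3-dien-2-yl}oxy)silane | C=C(O[Si](C(C)C)(C(C)C)C(C)C)C(=C)Cc1ccc(C)o1 | intermediate
4 | 2,2,2-trifluoroethyl prop-2-enoate | C=CC(=O)OCC(F)(F)F | starting material
5 | 2,2,2-trifluoroethyl (1R)-3-[(5-methylfuran-2-yl)methyl]-4-(triisopropylsilyloxy)cyclohex-3-ene-1-carboxylate | CC(C)[Si](C(C)C)(C(C)C)OC1=C(Cc2ccc(C)o2)C[C@H](C(=O)OCC(F)(F)F)CC1 | intermediate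
6 | (1R)-N-methoxy-N-methyl-3-[(5-methylfuran-2-yl)methyl]-4-(triisopropylsilyloxy)cyclohex-3-ene-1-carboxamide | CC(C)[Si](C(C)C)(C(C)C)OC1=C(Cc2ccc(C)o2)C[C@H](C(=O)N(C)OC)CC1 | intermediate
7 | (1R,3S)-N-methoxy-N-methyl-3-[(5-methylfuran-2-yl)methyl]-4-oxocyclohexane-1-carboxamide | O=C1CC[C@@H](C(=O)N(C)OC)C[C@H]1Cc1ccc(C)o1 | intermediate
8 | 5-(trifluoroacetyl) derivative of 7 (trifluoroacetyl ketone, epimers at C5 or enol) | O=C1C(C(=O)C(F)(F)F)C[C@@H](C(=O)N(C)OC)C[C@H]1Cc1ccc(C)o1 | intermediate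
9 | (1S,3S)-5-diazo-N-methoxy-N-methyl-3-[(5-methylfuran-2-yl)methyl]-4-oxocyclohexane-1-carboxamide | O=C1C(=[N+]=[N-])C[C@@H](C(=O)N(C)OC)C[C@H]1Cc1ccc(C)o1 | intermediate
10 | (1S,3S)-N-methoxy-N-methyl-3-[(5-methylfuran-2-yl)methyl]-4-(oxomethylidene)cyclopentane-1-carboxamide (ketene) | O=C=C1C[C@@H](C(=O)N(C)OC)C[C@H]1Cc1ccc(C)o1 | intermediate
11 | lithium enolate of methyl (2S,4S)-4-[methoxy(methyl)carbamoyl]-2-[(5-methylfuran-2-yl)methyl]cyclopentane-1-carboxylate | [Li+].[O-]C(OC)=C1C[C@@H](C(=O)N(C)OC)C[C@H]1Cc1ccc(C)o1 | intermediate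
12 | methyl (1R,2S,4S)-1-hydroxy-4-[methoxy(methyl)carbamoyl]-2-[(5-methylfuran-2-yl)methyl]cyclopentane-1-carboxylate | COC(=O)[C@@]1(O)C[C@@H](C(=O)N(C)OC)C[C@H]1Cc1ccc(C)o1 | intermediate
13 | methyl (1R,2S,4S)-2-(2,5-dioxohexyl)-1-hydroxy-4-[methoxy(methyl)carbamoyl]cyclopentane-1-carboxylate | COC(=O)[C@@]1(O)C[C@@H](C(=O)N(C)OC)C[C@H]1CC(=O)CCC(C)=O | intermediate
14 | methyl (1R,2S,4S)-1-hydroxy-4-[methoxy(methyl)carbamoyl]-2-(2-methyl-5-oxocyclopent-1-en-1-yl)cyclopentane-1-carboxylate | COC(=O)[C@@]1(O)C[C@@H](C(=O)N(C)OC)C[C@H]1C1=C(C)CCC1=O | intermediate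
15 | methyl (1R,2S,4S)-1-hydroxy-4-[methoxy(methyl)carbamoyl]-2-[(1S,2R)-2-methyl-5-oxocyclopentyl]cyclopentane-1-carboxylate | COC(=O)[C@@]1(O)C[C@@H](C(=O)N(C)OC)C[C@H]1[C@H]1C(=O)CC[C@H]1C | intermediate
16 | methyl (1R,2S,4S)-2-[(1S,5R)-2-(tert-butyldimethylsilyloxy)-5-methylcyclopent-2-en-1-yl]-1-hydroxy-4-[methoxy(methyl)carbamoyl]cyclopentane-1-carboxylate | COC(=O)[C@@]1(O)C[C@@H](C(=O)N(C)OC)C[C@H]1[C@H]1C(O[Si](C)(C)C(C)(C)C)=CC[C@H]1C | intermediate
17 | (1S,3R,4S)-4-[(1S,5R)-2-(tert-butyldimethylsilyloxy)-5-methylcyclopent-2-en-1-yl]-3-hydroxy-3-(hydroxymethyl)cyclopentane-1-carbaldehyde | OC[C@@]1(O)C[C@@H](C=O)C[C@H]1[C@H]1C(O[Si](C)(C)C(C)(C)C)=CC[C@H]1C | intermediate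
18 | (1R,2S,4S)-2-[(1S,5R)-2-(tert-butyldimethylsilyloxy)-5-methylcyclopent-2-en-1-yl]-4-ethynyl-1-(hydroxymethyl)cyclopentan-1-ol | OC[C@@]1(O)C[C@@H](C#C)C[C@H]1[C@H]1C(O[Si](C)(C)C(C)(C)C)=CC[C@H]1C | intermediate
19 | open methyl carbonate: lithium tertiary alkoxide of the ynoate that carries the primary methyl carbonate | [Li+].COC(=O)OC[C@@]1([O-])C[C@@H](C#CC(=O)OC)C[C@H]1[C@H]1C(O[Si](C)(C)C(C)(C)C)=CC[C@H]1C | intermediate
20 | methyl 3-[(5R,6S,8S)-6-[(1S,5R)-2-(tert-butyldimethylsilyloxy)-5-methylcyclopent-2-en-1-yl]-2-oxo-1,3-dioxaspiro[4.4]nonan-8-yl]prop-2-ynoate | O=C1OC[C@@]2(O1)C[C@@H](C#CC(=O)OC)C[C@H]2[C@H]1C(O[Si](C)(C)C(C)(C)C)=CC[C@H]1C | intermediate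
21 | methyl (2Z)-3-[(5R,6S,8S)-6-[(1S,5R)-2-(tert-butyldimethylsilyloxy)-5-methylcyclopent-2-en-1-yl]-2-oxo-1,3-dioxaspiro[4.4]nonan-8-yl]but-2-enoate | O=C1OC[C@@]2(O1)C[C@@H](/C(C)=C\C(=O)OC)C[C@H]2[C@H]1C(O[Si](C)(C)C(C)(C)C)=CC[C@H]1C | intermediate
22 | (1R,2S,4S)-2-[(1S,5R)-2-(tert-butyldimethylsilyloxy)-5-methylcyclopent-2-en-1-yl]-4-[(2Z)-4-hydroxybut-2-en-2-yl]-1-(hydroxymethyl)cyclopentan-1-ol | OC[C@@]1(O)C[C@@H](/C(C)=C\CO)C[C@H]1[C@H]1C(O[Si](C)(C)C(C)(C)C)=CC[C@H]1C | intermediate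
23 | (1R,2S,4S)-2-[(1S,5R)-2-(tert-butyldimethylsilyloxy)-5-methylcyclopent-2-en-1-yl]-4-[(2Z)-4-chlorobut-2-en-2-yl]-1-(hydroxymethyl)cyclopentan-1-ol | OC[C@@]1(O)C[C@@H](/C(C)=C\CCl)C[C@H]1[C@H]1C(O[Si](C)(C)C(C)(C)C)=CC[C@H]1C | intermediate
24 | (2-methylprop-1-en-1-yl)magnesium bromide | CC(C)=C[Mg]Br | starting material
25 | (1R,2S,4S)-2-[(1S,5R)-2-(tert-butyldimethylsilyloxy)-5-methylcyclopent-2-en-1-yl]-1-(hydroxymethyl)-4-[(2Z)-6-methylhepta-2,5-dien-2-yl]cyclopentan-1-ol | OC[C@@]1(O)C[C@@H](/C(C)=C\CC=C(C)C)C[C@H]1[C@H]1C(O[Si](C)(C)C(C)(C)C)=CC[C@H]1C | intermediate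
26 | [(1R,2S,4S)-2-[(1S,5R)-2-(tert-butyldimethylsilyloxy)-5-methylcyclopent-2-en-1-yl]-1-hydroxy-4-[(2Z)-6-methylhepta-2,5-dien-2-yl]cyclopentyl]methyl acetate | CC(=O)OC[C@@]1(O)C[C@@H](/C(C)=C\CC=C(C)C)C[C@H]1[C@H]1C(O[Si](C)(C)C(C)(C)C)=CC[C@H]1C | intermediate
27 | [(1R,2S,4S)-1-hydroxy-4-[(2Z)-6-methylhepta-2,5-dien-2-yl]-2-[(1S,2R)-2-methyl-5-oxocyclopent-3-en-1-yl]cyclopentyl]methyl acetate | CC(=O)OC[C@@]1(O)C[C@@H](/C(C)=C\CC=C(C)C)C[C@H]1[C@H]1C(=O)C=C[C@H]1C | intermediate
28 | [(1R,2S,4S)-4-[(2Z,4E)-6-hydroperoxy-6-methylhepta-2,4-dien-2-yl]-1-hydroxy-2-[(1S,2R)-2-methyl-5-oxocyclopent-3-en-1-yl]cyclopentyl]methyl acetate (CNP0204569.1) | CC(=O)OC[C@@]1(O)C[C@@H](/C(C)=C\C=C\C(C)(C)OO)C[C@H]1[C@H]1C(=O)C=C[C@H]1C | target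

## Step count and risks

Total step count: 20. Longest linear sequence: 20 steps (from 1; compounds 4 and 24 are purchased).

Steps most likely to fail:

1. Step 10 – poor facial selectivity of the hydrogenation: a hydroxyl-guided or unselective delivery of hydrogen to the tetrasubstituted enone would give the other cis pair of ring centers. The fallback sets out from 14 and returns at 15. CBS reduction of the enone carbonyl of 14 [(S)-2-methyl-CBS-oxazaborolidine (cat.), BH3·SMe2, THF, −20 °C] should give the allylic alcohol F1 with reagent-controlled (R) carbinol configuration. Hydrogenation directed by that allylic hydroxyl with [Ir(cod)(PCy3)(py)]PF6 under H2 in CH2Cl2 then delivers both hydrogens on the hydroxyl face, giving the cyclopentanol F2. Dess–Martin oxidation of the secondary alcohol leads back to 15.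

2. Step 20 – poor site and regioselectivity of the ene reaction: the second trisubstituted alkene may compete, and hydrogen may be abstracted from a methyl group instead of the doubly allylic CH2. The fallback sets out from 27 and returns at 28. Selenium-mediated peroxidation of the terminal alkene of 27 (PhSeBr, pyridine, 2-methoxypropan-2-yl hydroperoxide, CH2Cl2, −78 °C) should follow Markovnikov opening at the tertiary carbon and give the β-phenylselanyl peroxyketal F3. Oxidation with m-CPBA at −78 °C and base-free syn-elimination of the selenoxide away from the oxygenated carbon give the (E)-allylic peroxyketal F4. Mild hydrolysis (AcOH, THF, H2O, rt) frees the hydroperoxide 28.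

3. Step 7 – loss of material in the one-flask contraction and hydroxylation: the ketene may dimerise, the enolate may be quenched by proton transfer, or it may add to the sulfonimine by-product. The fallback sets out from 9 and returns at 12. Photolysis of 9 in methanol traps the ketene directly as the ring-contracted methyl ester F5 (mixture at the ester-bearing carbon). Separate enolisation of the ester with KN(SiMe3)2 in THF at −78 °C (the amide α-hydrogen is less acidic) and oxidation with 2-(benzenesulfonyl)-3-phenyloxaziridine from the face anti to the ring substituents give 12.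

Further compounds
F1 | step 10 | methyl (1R,2S,4S)-1-hydroxy-2-[(5R)-5-hydroxy-2-methylcyclopent-1-en-1-yl]-4-[methoxy(methyl)carbamoyl]cyclopentane-1-carboxylate | COC(=O)[C@@]1(O)C[C@@H](C(=O)N(C)OC)C[C@H]1C1=C(C)CC[C@H]1O
F2 | step 10 | methyl (1R,2S,4S)-1-hydroxy-2-[(1S,2R,5R)-2-hydroxy-5-methylcyclopentyl]-4-[methoxy(methyl)carbamoyl]cyclopentane-1-carboxylate | COC(=O)[C@@]1(O)C[C@@H](C(=O)N(C)OC)C[C@H]1[C@H]1[C@H](O)CC[C@H]1C
F3 | step 20 | [(1R,2S,4S)-1-hydroxy-4-[(2Z)-6-[(2-methoxypropan-2-yl)peroxy]-6-methyl-5-(phenylselanyl)hept-2-en-2-yl]-2-[(1S,2R)-2-methyl-5-oxocyclopent-3-en-1-yl]cyclopentyl]methyl acetate | CC(=O)OC[C@@]1(O)C[C@@H](/C(C)=C\CC([Se]c2ccccc2)C(C)(C)OOC(C)(C)OC)C[C@H]1[C@H]1C(=O)C=C[C@H]1C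
F4 | step 20 | [(1R,2S,4S)-1-hydroxy-4-[(2Z,4E)-6-[(2-methoxypropan-2-yl)peroxy]-6-methylhepta-2,4-dien-2-yl]-2-[(1S,2R)-2-methyl-5-oxocyclopent-3-en-1-yl]cyclopentyl]methyl acetate | CC(=O)OC[C@@]1(O)C[C@@H](/C(C)=C\C=C\C(C)(C)OOC(C)(C)OC)C[C@H]1[C@H]1C(=O)C=C[C@H]1C
F5 | step 7 | methyl (2S,4S)-4-[methoxy(methyl)carbamoyl]-2-[(5-methylfuran-2-yl)methyl]cyclopentane-1-carboxylate | COC(=O)C1C[C@@H](C(=O)N(C)OC)C[C@H]1Cc1ccc(C)o1
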